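**Retrosynthetic overview**
1. Feature: number the cyclopentane C1 (amino acid carbon), C2 (octanoyloxy CH), C3 (phenyl carbinol), C4 and C5 (CH2, C5 next to C1). The C1–N and C3–O bonds lie cis-1,3 on one face with C2 between them, and the C2 ester oxygen lies on the other face. Joining N to O gives a 2-oxa-3-azabicyclo[2.2.1]heptane with C2 as the one-atom bridge.
2. Disconnections: hydrogenolysis (benzyl ester, N-1-phenylethyl) and N–O reduction lead back to this bicycle. Retro-[3+2] across C1–C2 and O–C3 then opens it to an acyclic C1 ketonitrone, tethered by two carbons to an (E)-enol octanoate C2=C3.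
3. Ring order: there is no ring before the key step. Cyclopentane and isoxazolidine close together in it, and the isoxazolidine is opened again afterwards.
4. The nitrone comes from an α-keto ester and (S)-N-(1-phenylethyl)hydroxylamine. The keto group stays masked as a silyl-protected carbinol until the enol octanoate is in place, because a free 2,6-dioxo ester (a 1,5-dicarbonyl) would close to a dihydropyranol and be acylated at the wrong oxygen.
5. The chain comes from 4-benzoylbutyric acid, which holds the carboxyl carbon, C1, C5, C4, C3 and the phenyl group. A methoxymethylene Wittig reaction adds C2 and an enolate hydroxylation adds the oxygen at C1.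

Key step: step 10

Assumption: the (S)-1-phenylethyl group is taken to favour the (1S,4S,7R) adduct, or at least to allow its separation. If the sense is the opposite, the (R)-hydroxylamine is used, since the auxiliary carbon is lost in the last step.
Locants: in the hexanoate names, C2 = ring C1, C3 = ring C5, C4 = ring C4, C5 = ring C3 and C6 = ring C2.

Step 1
Reactants: 1 4-benzoylbutyric acid (5-oxo-5-phenylpentanoic acid); 2 benzyl bromide
Product: 3 benzyl 5-oxo-5-phenylpentanoate
Conditions: K2CO3, DMF, rt
Reagents that add atoms: benzyl bromide (2), BrCc1ccccc1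
Why: Carboxylate O-alkylation (SN2 on benzyl bromide) leaves the aryl ketone alone and installs an ester that falls in the final hydrogenolysis.

Step 2
Reactants: 3 benzyl 5-oxo-5-phenylpentanoate; 4 (methoxymethyl)triphenylphosphonium chloride
Product: 6 benzyl 6-methoxy-5-phenylhex-5-enoate (E/Z mixture), via methoxymethylidene ylide 5 (not isolated)
Conditions: 4, KOtBu, THF, 0 °C; then 3, 0 °C to rt
Reagents that add atoms: (methoxymethyl)triphenylphosphonium chloride (4), COC[P+](c1ccccc1)(c1ccccc1)c1ccccc1.[Cl-]
Why: In this Wittig olefination the preformed non-stabilised ylide (no free alkoxide left) adds to the aryl ketone far faster than to the ester and brings in C2 as a masked aldehyde, and the alkene geometry does not matter because step 5 erases it.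

Step 3
Reactants: 6 benzyl 6-methoxy-5-phenylhex-5-enoate
Product: 8 benzyl 2-hydroxy-6-methoxy-5-phenylhex-5-enoate (racemic carbinol, E/Z mixture), via potassium ester enolate 7 (not isolated)
Conditions: KN(SiMe3)2, THF, −78 °C; 2-(phenylsulfonyl)-3-phenyloxaziridine, −78 °C; AcOH quench
Reagents that add atoms: 2-(phenylsulfonyl)-3-phenyloxaziridine (Davis oxaziridine), O=S(=O)(c1ccccc1)N1OC1c1ccccc1
Why: In this Davis enolate hydroxylation the ester α-CH2 (future C1) is the only acidic position now that the ketone is gone, the potassium enolate takes oxygen from the oxaziridine, and the new carbinol centre is racemic and is erased in step 8.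

Step 4
Reactants: 8 benzyl 2-hydroxy-6-methoxy-5-phenylhex-5-enoate
Product: 9 benzyl 2-[(tert-butyldiphenylsilyl)oxy]-6-methoxy-5-phenylhex-5-enoate
Conditions: tBuPh2SiCl, imidazole, DMF, rt
Reagents that add atoms: tert-butyl(chloro)diphenylsilane, CC(C)(C)[Si](Cl)(c1ccccc1)c1ccccc1
Why: Imidazole-promoted silylation of a secondary alcohol gives a tert-butyldiphenylsilyl ether that outlasts the mineral acid of step 5 and stops this oxygen from forming a lactol with the coming aldehyde.

Step 5
Reactants: 9 benzyl 2-[(tert-butyldiphenylsilyl)oxy]-6-methoxy-5-phenylhex-5-enoate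
Product: 10 benzyl 2-[(tert-butyldiphenylsilyl)oxy]-6-oxo-5-phenylhexanoate (diastereomer mixture)
Conditions: 3 M aq. HCl, THF, 40 °C
Reagents that add atoms: water, O
Why: Acid-catalysed enol ether hydrolysis (rate-limiting C-protonation, then hemiacetal collapse) frees the α-phenyl aldehyde while the benzyl ester and silyl ether tolerate the medium, and the new benzylic centre is a mixture that vanishes in step 6.

Step 6
Reactants: 10 benzyl 2-[(tert-butyldiphenylsilyl)oxy]-6-oxo-5-phenylhexanoate; 11 octanoic anhydride
Product: 12 benzyl (E)-2-[(tert-butyldiphenylsilyl)oxy]-6-(octanoyloxy)-5-phenylhex-5-enoate (racemic at C2)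
Conditions: 11, Et3N, DMAP (cat.), CH2Cl2, rt; chromatographic removal of the minor alkene isomer
Reagents that add atoms: octanoic anhydride (11), CCCCCCCC(=O)OC(=O)CCCCCCC
Why: In this DMAP-catalysed enolate O-acylation the α-phenyl aldehyde is the only carbonyl acidic enough for Et3N to enolise, the acylpyridinium captures the enolate oxygen, and the isomer with oxygen trans to phenyl (E, acyloxy cis to the chain) should prevail because it keeps the styrene planar.

Step 7
Reactants: 12 benzyl (E)-2-[(tert-butyldiphenylsilyl)oxy]-6-(octanoyloxy)-5-phenylhex-5-enoate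
Product: 13 benzyl (E)-2-hydroxy-6-(octanoyloxy)-5-phenylhex-5-enoate (racemic)
Conditions: HF·pyridine, pyridine, THF, 0 °C to rt
Reagents that add atoms: none
Why: Fluoride desilylation is driven by Si–F bond formation and runs in a weakly acidic medium that spares the base-sensitive enol ester and the benzyl ester.

Step 8
Reactants: 13 benzyl (E)-2-hydroxy-6-(octanoyloxy)-5-phenylhex-5-enoate
Product: 14 benzyl (E)-6-(octanoyloxy)-2-oxo-5-phenylhex-5-enoate
Conditions: Dess–Martin periodinane, CH2Cl2, rt
Reagents that add atoms: none
Why: Dess–Martin oxidation of an α-hydroxy ester gives the α-keto ester under neutral, water-free conditions that leave the enol ester C=C alone, and it removes the racemic centre.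

Step 9
Reactants: 14 benzyl (E)-6-(octanoyloxy)-2-oxo-5-phenylhex-5-enoate; 15 (S)-N-(1-phenylethyl)hydroxylamine
Product: 16 (E)-ketonitrone of 14, benzyl (2E,5E)-6-(octanoyloxy)-2-{oxido[(1S)-1-phenylethyl]iminio}-5-phenylhex-5-enoate (ester trans to the oxide oxygen, tether cis to it)
Conditions: 15 (1.0 equiv), 4 Å molecular sieves, CH2Cl2, rt to 40 °C
Reagents that add atoms: (S)-N-(1-phenylethyl)hydroxylamine (15), C[C@H](NO)c1ccccc1
Why: Nitrone formation by condensation of an N-alkylhydroxylamine with an activated ketone can occur only at the α-keto ester carbonyl because the aldehyde carbon is locked as its enol ester, the auxiliary centre is untouched, and C-ester ketonitrones place the ester trans to the oxide.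

Step 10
Reactants: 16 (E)-ketonitrone, (E)-enol octanoate
Product: 17 benzyl (1S,4S,7R)-7-(octanoyloxy)-1-phenyl-3-[(1S)-1-phenylethyl]-2-oxa-3-azabicyclo[2.2.1]heptane-4-carboxylate (bicycle C1 = ring C3, C4 = ring C1, C7 = ring C2; octanoate anti to the N–O bridge)
Conditions: toluene (0.01 M), 110 °C, sealed vessel; chromatographic separation from the diastereomeric adduct
Reagents that add atoms: none
Why: On heating, the nitrone (C1=N–O) and the enol ester (C2=C3) combine in one concerted, suprafacial [3+2] cycloaddition that makes C1–C2 and O–C3; the closest known reaction type is the bridged-mode intramolecular nitrone–olefin cycloaddition of C-(but-3-enyl) nitrones, and C-ester ketonitrones are known partners of electron-rich alkenes. The cyclopentane closes through C1–C2 with both alkene carbons inside the new ring, and the isoxazolidine closes at the same time through O–C3, so that N–O spans C1 and C3 as a two-atom bridge (bridged, not fused, mode), the fused alternative needing C1–C3 bonding and a cyclobutane. Regioselectivity is thus set by the two-carbon tether and is backed electronically, because phenyl and alkyl at C3 outweigh the weak acyloxy donor at C2, which leaves C2 the larger HOMO coefficient for the ester-lowered LUMO at C1. C1 and C3 are tied to each other by the bridge, which forces N and O onto one face of the carbocycle, and C2 is set by suprafacial addition to the geometrically pure (E)-alkene, whose acyloxy group lies cis to the tether and so ends anti to the N–O bridge, trans to both heteroatoms. The absolute sense rests on the (S)-1-phenylethyl group on nitrogen, which makes the two mirror-related ways of folding the tether diastereomeric, so the wanted adduct is favoured or at least separable. Only the (E)-nitrone, with the tether cis to the oxide oxygen, can fold in this way; C-ester nitrones isomerise on heating, so any (Z) form feeds into it, and chelating Lewis acids are left out because they would hold ester and oxide on the same side.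

Step 11
Reactants: 17 bicyclic isoxazolidine
Product: 18 benzyl (1S,2R,3S)-3-hydroxy-2-(octanoyloxy)-3-phenyl-1-{[(1S)-1-phenylethyl]amino}cyclopentane-1-carboxylate
Conditions: Zn dust, AcOH, rt to 40 °C
Reagents that add atoms: none
Why: Reductive isoxazolidine N–O cleavage by electron transfer from Zn breaks no C–N or C–O bond, so all three ring centres are kept, and the trans relation of the octanoate to the new NH and OH blocks acyl migration.

Step 12
Reactants: 18 N-(1-phenylethyl) amino alcohol benzyl ester
Product: 19 Fusarilin A, (1S,2R,3S)-1-amino-3-hydroxy-2-(octanoyloxy)-3-phenylcyclopentane-1-carboxylic acid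
Conditions: H2 (1 atm), Pd(OH)2/C, MeOH, rt
Reagents that add atoms: none
Why: Catalytic hydrogenolysis cleaves the benzylic C–O bond of the ester and the benzylic C–N bond of the auxiliary, whereas the tertiary benzylic carbinol is inert in neutral medium and the aliphatic octanoate is not affected.

**Compound list**
1 | 4-benzoylbutyric acid (5-oxo-5-phenylpentanoic acid) | O=C(O)CCCC(=O)c1ccccc1 | starting material
2 | benzyl bromide | BrCc1ccccc1 | starting material
3 | benzyl 5-oxo-5-phenylpentanoate | O=C(CCCC(=O)OCc1ccccc1)c1ccccc1 | intermediate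
4 | (methoxymethyl)triphenylphosphonium chloride | COC[P+](c1ccccc1)(c1ccccc1)c1ccccc1.[Cl-] | starting material
5 | (methoxymethylidene)triphenylphosphorane | COC=P(c1ccccc1)(c1ccccc1)c1ccccc1 | intermediate
6 | benzyl 6-methoxy-5-phenylhex-5-enoate (E/Z) | COC=C(CCCC(=O)OCc1ccccc1)c1ccccc1 | intermediate
7 | potassium enolate of 6 | COC=C(CCC=C([O-])OCc1ccccc1)c1ccccc1.[K+] | intermediate
8 | benzyl 2-hydroxy-6-methoxy-5-phenylhex-5-enoate | COC=C(CCC(O)C(=O)OCc1ccccc1)c1ccccc1 | intermediate
9 | benzyl 2-[(tert-butyldiphenylsilyl)oxy]-6-methoxy-5-phenylhex-5-enoate | COC=C(CCC(O[Si](c1ccccc1)(c1ccccc1)C(C)(C)C)C(=O)OCc1ccccc1)c1ccccc1 | intermediate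
10 | benzyl 2-[(tert-butyldiphenylsilyl)oxy]-6-oxo-5-phenylhexanoate | O=CC(CCC(O[Si](c1ccccc1)(c1ccccc1)C(C)(C)C)C(=O)OCc1ccccc1)c1ccccc1 | intermediate
11 | octanoic anhydride | CCCCCCCC(=O)OC(=O)CCCCCCC | starting material
12 | benzyl (E)-2-[(tert-butyldiphenylsilyl)oxy]-6-(octanoyloxy)-5-phenylhex-5-enoate | CCCCCCCC(=O)O/C=C(/c1ccccc1)CCC(O[Si](c1ccccc1)(c1ccccc1)C(C)(C)C)C(=O)OCc1ccccc1 | intermediate
13 | benzyl (E)-2-hydroxy-6-(octanoyloxy)-5-phenylhex-5-enoate | CCCCCCCC(=O)O/C=C(/c1ccccc1)CCC(O)C(=O)OCc1ccccc1 | intermediate
14 | benzyl (E)-6-(octanoyloxy)-2-oxo-5-phenylhex-5-enoate | CCCCCCCC(=O)O/C=C(/c1ccccc1)CCC(=O)C(=O)OCc1ccccc1 | intermediate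
15 | (S)-N-(1-phenylethyl)hydroxylamine | C[C@H](NO)c1ccccc1 | starting material
16 | (E)-ketonitrone of 14, N-[(S)-1-phenylethyl], (E)-enol octanoate | CCCCCCCC(=O)O/C=C(/c1ccccc1)CC/C(C(=O)OCc1ccccc1)=[N+](\[O-])[C@@H](C)c1ccccc1 | intermediate
17 | benzyl (1S,4S,7R)-7-(octanoyloxy)-1-phenyl-3-[(1S)-1-phenylethyl]-2-oxa-3-azabicyclo[2.2.1]heptane-4-carboxylate | CCCCCCCC(=O)O[C@@H]1[C@]2(C(=O)OCc3ccccc3)CC[C@@]1(c3ccccc3)ON2[C@@H](C)c3ccccc3 | intermediate
18 | benzyl (1S,2R,3S)-3-hydroxy-2-(octanoyloxy)-3-phenyl-1-{[(1S)-1-phenylethyl]amino}cyclopentane-1-carboxylate | CCCCCCCC(=O)O[C@@H]1[C@](N[C@@H](C)c2ccccc2)(C(=O)OCc2ccccc2)CC[C@]1(O)c1ccccc1 | intermediate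
19 | Fusarilin A | CCCCCCCC(=O)O[C@@H]1[C@](N)(C(=O)O)CC[C@]1(O)c1ccccc1 | target

Total step count: 12. Longest linear sequence: 12 steps (from 1).

**Steps most likely to fail**

**Step 10.**
- What may go wrong: ring closure may be slow or reversible at the crowded trisubstituted enol ester, because the adduct carries norbornane-type strain and gives up both the styrene and the nitrone–ester conjugation.
- The nitrone may also decay thermally, by prototropic shift into the benzylic N-substituent or by loss of styrene.
- The facial bias of the auxiliary may be weak.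
- Fallback (from 13, back at 19): the dipole is changed to a silyl nitronate. This is the more reactive partner used in intramolecular silyl nitronate–olefin cycloaddition, and it has an oxygen cis to the tether in either geometry.
- Appel bromination of 13 (CBr4, PPh3, CH2Cl2) gives benzyl (E)-2-bromo-6-(octanoyloxy)-5-phenylhex-5-enoate F1.
- Kornblum displacement (NaNO2, phloroglucinol, DMF) gives benzyl (E)-2-nitro-6-(octanoyloxy)-5-phenylhex-5-enoate F2.
- Me3SiCl and Et3N in toluene give the trimethylsilyl nitronate of the nitro ester F3. It is not isolated and on warming should close in the same bridged, suprafacial sense to racemic benzyl 7-(octanoyloxy)-1-phenyl-3-[(trimethylsilyl)oxy]-2-oxa-3-azabicyclo[2.2.1]heptane-4-carboxylate F4.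
- Zn in AcOH cleaves both N–O bonds. Preparative chromatography on a chiral stationary phase then gives benzyl (1S,2R,3S)-1-amino-3-hydroxy-2-(octanoyloxy)-3-phenylcyclopentane-1-carboxylate F5.
- Hydrogenolysis of the benzyl ester (H2, Pd/C, MeOH) gives 19. Absolute configuration then comes from resolution instead of an auxiliary.

**Step 9.**
- What may go wrong: dehydration of the carbinolamine at a hindered ketone may be sluggish, and octanoyl may transfer from the enol ester (whose leaving group is about as good as a phenoxide) to the free hydroxylamine.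
- Fallback (from 15 and 14, back at 16): the condensation is driven by silicon instead of by loss of water.
- Silylation of 15 (Me3SiCl, Et3N, Et2O) gives N,O-bis(trimethylsilyl)-N-[(1S)-1-phenylethyl]hydroxylamine F6.
- F6 has no free N–H or O–H to be acylated. With 14 in warm toluene it should give 16 by addition to the ketone and elimination of the disiloxane.

**Step 6.**
- What may go wrong: geometric control in the O-acylation may be weak, or the isomers may not separate. Either would carry the C2 epimer into the key step.
- Fallback (from 10, back at 12): the geometry is fixed on a silyl enol ether first.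
- Soft enolisation of 10 (tBuMe2SiOTf, Et3N, CH2Cl2, 0 °C) should give benzyl (E)-6-[(tert-butyldimethylsilyl)oxy]-2-[(tert-butyldiphenylsilyl)oxy]-5-phenylhex-5-enoate F7. Its bulkier silyloxy group raises the preference for oxygen trans to phenyl, and it is robust enough to be freed of its isomer on silica.
- Fluoride-catalysed O-acylation uses octanoyl fluoride F8 (from octanoyl chloride and KHF2) and catalytic Bu4N[Ph3SiF2] in THF at low temperature. It exchanges silicon for the octanoyl group with retention of the alkene geometry and gives 12.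

**Further compounds**
F1 | step 10 | benzyl (E)-2-bromo-6-(octanoyloxy)-5-phenylhex-5-enoate | CCCCCCCC(=O)O/C=C(/c1ccccc1)CCC(Br)C(=O)OCc1ccccc1
F2 | step 10 | benzyl (E)-2-nitro-6-(octanoyloxy)-5-phenylhex-5-enoate | CCCCCCCC(=O)O/C=C(/c1ccccc1)CCC([N+](=O)[O-])C(=O)OCc1ccccc1
F3 | step 10 | trimethylsilyl nitronate of the nitro ester | CCCCCCCC(=O)O/C=C(/c1ccccc1)CCC(C(=O)OCc1ccccc1)=[N+]([O-])O[Si](C)(C)C
F4 | step 10 | benzyl 7-(octanoyloxy)-1-phenyl-3-[(trimethylsilyl)oxy]-2-oxa-3-azabicyclo[2.2.1]heptane-4-carboxylate (racemic, wanted enantiomer drawn) | CCCCCCCC(=O)O[C@@H]1[C@]2(C(=O)OCc3ccccc3)CC[C@@]1(c3ccccc3)ON2O[Si](C)(C)C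
F5 | step 10 | benzyl (1S,2R,3S)-1-amino-3-hydroxy-2-(octanoyloxy)-3-phenylcyclopentane-1-carboxylate | CCCCCCCC(=O)O[C@@H]1[C@](N)(C(=O)OCc2ccccc2)CC[C@]1(O)c1ccccc1
F6 | step 9 | N,O-bis(trimethylsilyl)-N-[(1S)-1-phenylethyl]hydroxylamine | C[C@H](N(O[Si](C)(C)C)[Si](C)(C)C)c1ccccc1
F7 | step 6 | benzyl (E)-6-[(tert-butyldimethylsilyl)oxy]-2-[(tert-butyldiphenylsilyl)oxy]-5-phenylhex-5-enoate | CC(C)(C)[Si](C)(C)O/C=C(/c1ccccc1)CCC(O[Si](c1ccccc1)(c1ccccc1)C(C)(C)C)C(=O)OCc1ccccc1
F8 | step 6 | octanoyl fluoride | CCCCCCCC(=O)F
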